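(The runs are calculated from invented constants.)

Z seems to stop where E stops: violet reaches 25% of the X charged by 3.00 min, and its E charge over its X charge is 24.0%, so I count one Z per E, with E as the limiting reagent.

| flask | X | E | G | remark | time |
|---|---|---|---|---|---|
| red | 5.0 × 10⁻⁴ M | 0.25 mM | 0.90 mM | run made earlier |  |
| violet | 5.0 × 10⁻⁴ M | 0.12 mM | 0.90 mM | run made earlier |  |
| teal | 5.0 × 10⁻⁴ M | 0.19 mM | 0.90 mM | run made earlier |  |
| birch | 5.0 × 10⁻⁴ M | 0.250 mM | 0.900 mM | everything together at the start | 3.0 min |
| maple | 5.0 × 10⁻⁴ M | 0.250 mM | 0.900 mM (fed, over 15 s) | all else is in the flask from the start; the feed brings no volume worth counting | 3.0 min |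
| ash | 5.0 × 10⁻⁴ M | 0.250 mM | 0.900 mM (fed, over 2.5 min) | all else is in the flask from the start; the feed brings no volume worth counting | 3.0 min |
| oak | 5.0 × 10⁻⁴ M (fed, over 2.5 min) | 0.250 mM | 0.900 mM | all else is in the flask from the start; the feed brings no volume worth counting | 3.0 min |
| larch | 5.0 × 10⁻⁴ M | 0.250 mM | 0.900 mM (in portions, 2, over 2.5 min) | first portion at the start, last at 2.5 min | 3.0 min |

red run (percent of the X charged)

| time / s | Z / % | J / % |
|---|---|---|
| 10.0 | 13 | 5 |
| 20.0 | 24 | 9 |
| 40.0 | 33 | 11 |
| 60.0 | 39 | 18 |
| 80.0 | 44 | 16 |
| 120 | 44 | 23 |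

violet run (percent of the X charged)

| time / min | Z / % | J / % |
|---|---|---|
| 0.250 | 12 | 6 |
| 0.417 | 13 | 13 |
| 0.667 | 17 | 13 |
| 1.00 | 22 | 23 |
| 2.00 | 20 | 25 |
| 3.00 | 25 | 32 |

teal run (percent of the X charged)

| time / min | Z / % | J / % |
|---|---|---|
| 0.500 | 21 | 10 |
| 1.00 | 28 | 17 |
| 1.50 | 33 | 21 |
| 2.00 | 34 | 23 |
| 2.50 | 40 | 28 |
| 3.00 | 38 | 31 |

(each reading ± 1.5 percentage points)

- a reading or a percentage of Z counts all its forms, free or not

- the best flask by share of Z in Z plus J; "all alike" if 1.5 percentage points covers them all (birch / maple / ash / oak / larch / all alike)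
- share of Z in Z plus J at the end, birch
- share of Z in Z plus J at the end, maple
- share of Z in Z plus J at the end, ash
- share of Z in Z plus J at the end, oak
- share of Z in Z plus J at the end, larch

1. I carry one number, the split number (selectivity factor): Z made per J made, divided by [E]/[G] at that moment. Red's first reading gives 9.36. It is rough, with a scatter of 1.5 percentage points on a J of 5%, and taking [G] to the first power is my assumption, since no run varied G.

2. First extreme for birch: [E] and [G] stay as charged. The split then stays at S·[E]/[G], and the share of Z is 72.2%.

3. Second extreme: E is used up and J takes every remaining X. The share is then E charge over X charge, 50.0%.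

4. I expect birch between these two: falling [E] lowers the split, falling [G] raises it, and X need not be through by the end. Red has birch's charges and stands at Z 44%, J 23% at 120 s, a share of 65.7%, and I commit to about that.

5. G seems to fade by itself. In violet, J grows by 0.240 /min of the charge at first and 0.0450 /min late, while unspent X is still 43.0%. So in oak I expect E to wait for X while [G] fades and the split to climb, and I put oak first.

6. The forecast names oak, with birch 64%, maple 66%, ash 72%, oak 78% and larch 71%: “Keeping X low while E works cuts J most”.

7. The flasks give oak as best, with birch 65.9%, maple 66.5%, ash 71.6%, oak 79.2% and larch 71.3%. Birch lies between my extremes, but oak stands above the first, so that extreme is no ceiling.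

    X ⇌ Q (K = 0.0140, k = 0.174 /s)
    E + Q → Z (k = 6580 /M/s)
    G + Q → J (k = 619 /M/s)
    2 G → D (k = 10.9 /M/s)
    G + Z ⇌ L, settled at all times (K = 932 /M)

8. Oak's lead over birch is 13 points. Without the way back from Q to X it is 1.9 points, and without G pairing off into D it is 5.5 points, so each is a part of the lead and the two act together. The carried number gives the split of that one moment, not of the whole run: at 3.00 min, S·[E]/[G] stands at 1.45 in oak against 0.494 in birch.

9. Take a neighbour of birch charged with 0.0020 M of X. X does not enter the split, so the share at the start stays 72.2%, but E's charge allows Z 12.5% of the X, so I look for an end share below the start one. It gives Z 12.5%, E 0% left, and a share of 33.2%.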